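**Retrosynthetic overview**

- Target numbering, used for all intermediates: ring C1 (quaternary; CH3 and the Z-chlorovinyl group C7=C8), C2 (CH2), C3 (CBr carrying C9H2Br), C4 (CHCl), C5 (CH2), C6 (CHCl). The route rests on the two ring chlorides at C4 and C6, 1,3-related across C5, with C4 next to C3: a Cl2CH–C(=O) unit at C4/C3 and a C5=C6 vinyl group on C1 deliver both when a C–Cl bond is added across the alkene.
- Endgame: C3(Br)–C9H2Br from Br2 and a C3 exocyclic methylene (made from the C3 ketone); the Z-C7=C8 chloroalkene from a Wittig reaction of the C7 aldehyde, carried as its dimethyl acetal.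
- The cyclohexane, the only ring, is closed in one step by copper-catalysed chlorine atom-transfer radical cyclisation of the acyclic dichloromethyl ketone 10 (C4–C5 and C6–Cl formed, 6-endo).
- Ketone 10 comes from a Weinreb amide and LiCHCl2; the C1 quaternary centre comes from a palladium-catalysed asymmetric allylic alkylation of isoprene monoepoxide with dimethyl malonate (malonate supplies C2 and C3, the epoxide CH2O becomes C7).

Key step: step 7

Assumption: the (S,S)-enantiomer of the bisphosphine ligand in step 1 is taken to give the (S)-configured adduct 3; if the sense of induction is the opposite, the (R,R)-ligand is used and nothing else changes.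

**Route**

Step 1
Reactants: 1 2-ethenyl-2-methyloxirane (isoprene monoepoxide, racemic); 2 dimethyl malonate
Product: 4 methyl (4S)-4-ethenyl-4-methyl-2-oxooxolane-3-carboxylate (both C3 epimers), via open-chain adduct 3 (not isolated)
Conditions: Pd2(dba)3·CHCl3 (1 mol %), N,N'-[(1S,2S)-cyclohexane-1,2-diyl]bis[2-(diphenylphosphanyl)naphthalene-1-carboxamide] (3 mol %), CH2Cl2, rt; then TsOH·H2O (5 mol %), PhMe, 60 °C
Reagents that add atoms: none
Why: Tsuji–Trost-type dynamic kinetic asymmetric allylic alkylation of a vinyl epoxide: zerovalent palladium opens racemic 1 to interconverting π-allyl alkoxides, the alkoxide deprotonates the malonate and steers it to the adjacent, more substituted allyl terminus, the chiral ligand pocket sets the C1 quaternary centre (S in 3), and the neopentyl alcohol then lactonises onto one ester under acid.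

Step 2
Reactants: 4 methyl (4S)-4-ethenyl-4-methyl-2-oxooxolane-3-carboxylate
Product: 5 (4R)-4-ethenyl-4-methyloxolan-2-one
Conditions: LiCl, H2O, DMSO, 150 °C
Reagents that add atoms: none
Why: Krapcho dealkoxycarbonylation (chloride demethylates the activated ester, the carboxylate loses CO2, the lactone enolate is protonated); the quaternary centre bears no hydrogen and is untouched, the descriptor changing only through CIP priorities.

Step 3
Reactants: 5 (4R)-4-ethenyl-4-methyloxolan-2-one
Product: 6 (3R)-3-(hydroxymethyl)-N-methoxy-N,3-dimethylpent-4-enamide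
Conditions: MeNH(OMe)·HCl, AlMe3, CH2Cl2, 0 °C to rt; aq. KNaC4H4O6 work-up; used at once
Reagents that add atoms: N,O-dimethylhydroxylamine hydrochloride, CNOC.Cl
Why: Weinreb aminolysis of a lactone by the aluminium amide formed from AlMe3 and the amine salt opens the ring to the γ-hydroxy Weinreb amide, which is oxidised without storage because it can relactonise.

Step 4
Reactants: 6 (3R)-3-(hydroxymethyl)-N-methoxy-N,3-dimethylpent-4-enamide
Product: 7 (3R)-3-formyl-N-methoxy-N,3-dimethylpent-4-enamide
Conditions: Dess–Martin periodinane, CH2Cl2, 0 °C to rt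
Reagents that add atoms: none
Why: Dess–Martin oxidation of the neopentyl primary alcohol is fast enough to outrun relactonisation, and the aldehyde has no α-hydrogen, so it can neither epimerise nor move into conjugation with the vinyl group.

Step 5
Reactants: 7 (3R)-3-formyl-N-methoxy-N,3-dimethylpent-4-enamide
Product: 8 (3R)-3-(dimethoxymethyl)-N-methoxy-N,3-dimethylpent-4-enamide
Conditions: HC(OMe)3, MeOH, TsOH·H2O (cat.), rt
Reagents that add atoms: methanol, CO; trimethyl orthoformate, COC(OC)OC
Why: Acid-catalysed acetalisation driven by the orthoformate as water scavenger masks C7 as a base-stable dimethyl acetal, while the Weinreb amide and the vinyl group are inert to these conditions.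

Step 6
Reactants: 8 (3R)-3-(dimethoxymethyl)-N-methoxy-N,3-dimethylpent-4-enamide
Product: 10 (4R)-1,1-dichloro-4-(dimethoxymethyl)-4-methylhex-5-en-2-one, via lithium hemiaminal adduct 9 (not isolated)
Conditions: CH2Cl2, LiN(i-Pr)2, THF, −95 °C; add 8; AcOH quench at −78 °C
Reagents that add atoms: dichloromethane, ClCCl
Why: Addition of pre-formed LiCHCl2 to a Weinreb amide gives the chelated tetrahedral adduct 9, which collapses to the dichloromethyl ketone only on the cold acidic quench, so over-addition and enolate chemistry of the acidic product are avoided (known acylation of dihalomethyllithiums).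

Step 7
Reactants: 10 (4R)-1,1-dichloro-4-(dimethoxymethyl)-4-methylhex-5-en-2-one
Product: 12 (2R,4S,5S)-2,4-dichloro-5-(dimethoxymethyl)-5-methylcyclohexan-1-one, via C4-epimeric ketone 11 (not isolated)
Conditions: CuCl (15 mol %), tris(2-pyridylmethyl)amine (TPMA, 15 mol %), degassed ClCH2CH2Cl, 80 °C; then evaporate, LiCl, DMF, 40 °C
Reagents that add atoms: lithium chloride, [Li+].[Cl-] (chloride exchange at C4)
Why: Monovalent copper (CuCl/TPMA) reversibly abstracts one chlorine of the Cl2CH–C(=O) unit to give the electrophilic α-chloro-α-keto radical at C4 and [Cu(TPMA)Cl]Cl; the radical adds to the terminal vinyl carbon C5, and the secondary C6 radical takes chlorine from the divalent copper chloride complex, which regenerates the catalyst, so 10 is isomerised to the ring with no atom lost. The closest known reaction type is the copper-catalysed atom-transfer radical cyclisation of α,α-dichloro carbonyl compounds, and the cyclohexanone is closed 6-endo-trig, the normal mode for 2-oxohex-5-enyl radicals, whose in-chain carbonyl (here together with the quaternary allylic C1) disfavours 5-exo attack at C6. C6 is controlled by C1: in the chair of the cyclised radical the branched acetal carbon should take the equatorial site and methyl the axial one, so chlorine is delivered axially to the face anti to methyl, i.e. cis to the acetal arm. C4 is formed from the radical rotamer with chlorine syn to the carbonyl oxygen and so emerges equatorial in that chair, trans to the axial C6 chlorine (11); being α to the ketone it is then inverted by degenerate SN2 chloride exchange (LiCl, DMF) towards 12, whose chair has both chlorides and methyl equatorial and which the polar medium should favour, the other epimer being recycled. The step needs 6-endo over 5-exo closure, secured by the ketone inside the chain, and facial selectivity at C6, which rests only on the size difference between methyl and the acetal arm at C1 and is the least secure element of the route.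

Step 8
Reactants: 12 (2R,4S,5S)-2,4-dichloro-5-(dimethoxymethyl)-5-methylcyclohexan-1-one
Product: 13 (1S,2S,4R)-2,4-dichloro-1-(dimethoxymethyl)-1-methyl-5-methylidenecyclohexane
Conditions: Cp2Ti(μ-Cl)(μ-CH2)AlMe2 (Tebbe reagent), pyridine (cat.), THF/PhMe, −40 to 0 °C
Reagents that add atoms: Tebbe reagent, C[Al+]C.[Cl-].[CH2-2].[Ti+4].c1cc[cH-]c1.c1cc[cH-]c1
Why: Tebbe methylenation ([2+2] addition of Cp2Ti=CH2 to the C3 ketone and cycloreversion) is not basic, so the α-chloro ketone is neither enolised, epimerised at C4 nor sent down a Favorskii path, and the acetal is inert.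

Step 9
Reactants: 13 (1S,2S,4R)-2,4-dichloro-1-(dimethoxymethyl)-1-methyl-5-methylidenecyclohexane
Product: 14 (1S,2S,4R)-2,4-dichloro-1-methyl-5-methylidenecyclohexane-1-carbaldehyde
Conditions: TsOH·H2O (10 mol %), acetone/H2O, 40 °C
Reagents that add atoms: water, O
Why: Mild acid-catalysed acetal hydrolysis (transacetalisation to acetone) frees the C7 aldehyde, which has no α-hydrogen, under conditions too weak to ionise the secondary allylic chloride or to isomerise the exocyclic alkene.

Step 10
Reactants: 14 (1S,2S,4R)-2,4-dichloro-1-methyl-5-methylidenecyclohexane-1-carbaldehyde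
Product: 15 (1S,2S,4R)-2,4-dichloro-1-[(Z)-2-chloroethenyl]-1-methyl-5-methylidenecyclohexane
Conditions: [Ph3PCH2Cl]Cl, NaN(SiMe3)2, THF, −78 °C; add 14; to 0 °C
Reagents that add atoms: (chloromethyl)triphenylphosphonium chloride, ClC[P+](c1ccccc1)(c1ccccc1)c1ccccc1.[Cl-]
Why: Wittig reaction with Ph3P=CHCl under lithium-free conditions: kinetic formation of the cis-oxaphosphetane with the hindered α-quaternary aldehyde should give mainly the Z-chloroalkene, and the low temperature limits E2 loss of the allylic chloride.

Step 11
Reactants: 15 (1S,2S,4R)-2,4-dichloro-1-[(Z)-2-chloroethenyl]-1-methyl-5-methylidenecyclohexane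
Product: 16 (1S,2R,4S,5S)-1-bromo-1-(bromomethyl)-2,4-dichloro-5-[(Z)-2-chloroethenyl]-5-methylcyclohexane
Conditions: Br2 (1.0 equiv), CH2Cl2, −78 °C, dark
Reagents that add atoms: bromine, BrBr
Why: Electrophilic anti addition of Br2 to the 1,1-disubstituted C3=C9 alkene (the chlorovinyl group is deactivated): in the chair with both chlorides equatorial the axial chlorovinyl group shields the lower face of C3, so the bulky electrophile should form the bromonium ion on the upper face and bromide should then open it at the tertiary carbon C3 from the axial direction, giving axial C3–Br cis to C4–Cl and equatorial CH2Br (C3 = S).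

**Compound list**

1 | 2-ethenyl-2-methyloxirane (isoprene monoepoxide, racemic) | CC1(C=C)CO1 | starting material
2 | dimethyl malonate | COC(=O)CC(=O)OC | starting material
3 | dimethyl 2-[(2S)-1-hydroxy-2-methylbut-3-en-2-yl]propanedioate | OC[C@@](C)(C=C)C(C(=O)OC)C(=O)OC | intermediate
4 | methyl (4S)-4-ethenyl-4-methyl-2-oxooxolane-3-carboxylate (both C3 epimers) | COC(=O)C1C(=O)OC[C@@]1(C)C=C | intermediate
5 | (4R)-4-ethenyl-4-methyloxolan-2-one | O=C1C[C@@](C)(CO1)C=C | intermediate
6 | (3R)-3-(hydroxymethyl)-N-methoxy-N,3-dimethylpent-4-enamide | CON(C)C(=O)C[C@@](C)(CO)C=C | intermediate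
7 | (3R)-3-formyl-N-methoxy-N,3-dimethylpent-4-enamide | CON(C)C(=O)C[C@@](C)(C=O)C=C | intermediate
8 | (3R)-3-(dimethoxymethyl)-N-methoxy-N,3-dimethylpent-4-enamide | CON(C)C(=O)C[C@@](C)(C(OC)OC)C=C | intermediate
9 | lithium (4R)-1,1-dichloro-4-(dimethoxymethyl)-2-[methoxy(methyl)amino]-4-methylhex-5-en-2-olate (both C2 epimers) | [Li+].[O-]C(C(Cl)Cl)(N(C)OC)C[C@@](C)(C(OC)OC)C=C | intermediate
10 | (4R)-1,1-dichloro-4-(dimethoxymethyl)-4-methylhex-5-en-2-one | ClC(Cl)C(=O)C[C@@](C)(C(OC)OC)C=C | intermediate
11 | (2S,4S,5S)-2,4-dichloro-5-(dimethoxymethyl)-5-methylcyclohexan-1-one | C[C@@]1(C(OC)OC)CC(=O)[C@@H](Cl)C[C@@H]1Cl | intermediate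
12 | (2R,4S,5S)-2,4-dichloro-5-(dimethoxymethyl)-5-methylcyclohexan-1-one | C[C@@]1(C(OC)OC)CC(=O)[C@H](Cl)C[C@@H]1Cl | intermediate
13 | (1S,2S,4R)-2,4-dichloro-1-(dimethoxymethyl)-1-methyl-5-methylidenecyclohexane | C[C@@]1(C(OC)OC)CC(=C)[C@H](Cl)C[C@@H]1Cl | intermediate
14 | (1S,2S,4R)-2,4-dichloro-1-methyl-5-methylidenecyclohexane-1-carbaldehyde | C[C@@]1(C=O)CC(=C)[C@H](Cl)C[C@@H]1Cl | intermediate
15 | (1S,2S,4R)-2,4-dichloro-1-[(Z)-2-chloroethenyl]-1-methyl-5-methylidenecyclohexane | C[C@@]1(/C=C\Cl)CC(=C)[C@H](Cl)C[C@@H]1Cl | intermediate
16 | (1S,2R,4S,5S)-1-bromo-1-(bromomethyl)-2,4-dichloro-5-[(Z)-2-chloroethenyl]-5-methylcyclohexane | C[C@@]1(/C=C\Cl)C[C@@](Br)(CBr)[C@H](Cl)C[C@@H]1Cl | target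

Total step count: 11. Longest linear sequence: 11 steps (the route is fully linear from 1 and 2).

**Steps most likely to fail**

Step 7. The main danger is poor or inverted facial selectivity when chlorine is transferred to the C6 radical: methyl and the acetal carbon differ little in effective size, and only one syn-axial hydrogen discriminates them, so chlorine may enter cis to methyl. Lesser losses may come from 5-exo closure, from 1,5-hydrogen transfer of the acetal C–H to the C4 radical, and from an unfavourable C4 equilibrium (the unwanted C4 epimer is separated and returned to the LiCl/DMF exchange). The fallback exchanges the steric roles at C1: the branched acetal is replaced by a linear nitrile, smaller than methyl, so that methyl is the only bulky neighbour of C6 and the chlorine donor should enter anti to it. It sets out from aldehyde 7 and comes back at aldehyde 14. Aldehyde 7 is converted by I2 and aqueous NH3 in THF into the cyano Weinreb amide F1. LiCHCl2, used as in step 6, then gives the cyano dichloromethyl ketone F2, and CuCl/TPMA cyclisation as in step 7 gives the cyano ketone F3. Methylenation with Cp2Ti(μ-Cl)(μ-CH2)AlMe2 at −40 °C, where the ketone reacts much faster than the hindered tertiary nitrile, gives the cyano alkene F4. Reduction with i-Bu2AlH at −78 °C and hydrolysis of the aldimine with dilute aqueous HCl return the route at 14.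

Step 10. The Wittig reaction with Ph3P=CHCl may show low Z/E selectivity, and the basic ylide may cause dehydrochlorination of the allylic chloride. The fallback builds the Z geometry by syn addition of hydrogen to an alkyne; it sets out from aldehyde 14 and comes back at diene 15. Aldehyde 14 is homologated with dimethyl (1-diazo-2-oxopropyl)phosphonate and K2CO3 in MeOH (Ohira–Bestmann reaction) to the terminal alkyne F5. Deprotonation with LiN(SiMe3)2 at −78 °C and trapping with N-chlorosuccinimide give the chloroalkyne F6. Diimide, generated from 2-nitrobenzenesulfonyl hydrazide and Et3N, should reduce the haloalkyne faster than the hindered 1,1-disubstituted alkene and deliver the Z-chloroalkene 15 by cis hydrogen transfer.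

Step 11. Bromide may open the bromonium ion at the primary carbon C9, or the bromonium ion may form on the lower face; either course gives the wrong configuration at C3. The fallback moves from kinetic to thermodynamic control; it sets out from diene 15 and comes back at target 16. The bromination mixture containing the C3-epimeric dibromide F7 is not separated but warmed in MeCN, with ZnBr2 (cat.) if needed. 1,2-Dibromides of this kind interconvert through the bromonium–bromide ion pair (dibromide mutarotation), which exchanges the two bromines with inversion at C3. The equilibrium should lie on the side of 16, in which the larger CH2Br group is equatorial and not syn-axial to the chlorovinyl group.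

**Further compounds**

F1 | step 7 | (3R)-3-cyano-N-methoxy-N,3-dimethylpent-4-enamide | CON(C)C(=O)C[C@@](C)(C#N)C=C
F2 | step 7 | (2R)-2-(3,3-dichloro-2-oxopropyl)-2-methylbut-3-enenitrile | ClC(Cl)C(=O)C[C@@](C)(C#N)C=C
F3 | step 7 | (1S,2S,4R)-2,4-dichloro-1-methyl-5-oxocyclohexane-1-carbonitrile | C[C@@]1(C#N)CC(=O)[C@H](Cl)C[C@@H]1Cl
F4 | step 7 | (1S,2S,4R)-2,4-dichloro-1-methyl-5-methylidenecyclohexane-1-carbonitrile | C[C@@]1(C#N)CC(=C)[C@H](Cl)C[C@@H]1Cl
F5 | step 10 | (1S,2S,4R)-2,4-dichloro-1-ethynyl-1-methyl-5-methylidenecyclohexane | C[C@@]1(C#C)CC(=C)[C@H](Cl)C[C@@H]1Cl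
F6 | step 10 | (1S,2S,4R)-2,4-dichloro-1-(chloroethynyl)-1-methyl-5-methylidenecyclohexane | C[C@@]1(C#CCl)CC(=C)[C@H](Cl)C[C@@H]1Cl
F7 | step 11 | (1R,2R,4S,5S)-1-bromo-1-(bromomethyl)-2,4-dichloro-5-[(Z)-2-chloroethenyl]-5-methylcyclohexane | C[C@@]1(/C=C\Cl)C[C@](Br)(CBr)[C@H](Cl)C[C@@H]1Cl
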